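## Structural features

The target is one carbocycle, a cyclopent-2-enone (C1 carbonyl, C2=C3), with all its complexity on the two sp3 ring carbons. C4 bears an acetoxy group and a 7-carboxyheptyl chain; C5 bears H and a (2Z)-pent-2-enyl chain. In the systematic names below, C4 is position 1 and the carbonyl is position 4 of a cyclopent-2-en-1-yl group. The two stereocentres are adjacent: C4 (R) is fully substituted, oxygenated and cannot epimerise, while C5 (R) is α to the ketone and can. Acetoxy and pentenyl are cis, so the two carbon chains are trans. Fragile groups are: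
- the β-acetoxy ketone (E1cB loss of acetic acid with base);
- the free tertiary aldol that precedes it (retro-aldol and drift to the 2,3-dialkyl-4-hydroxy isomer with base);
- the skipped (Z)-alkene (migration into conjugation, epoxidation, hydrogenation);
- the allylic acetate toward zerovalent palladium;
- the acetate/carboxylic acid pair, which must be told apart at the end.

The real difficulty is the enantioselective construction of the oxygenated quaternary C4 next to the enolisable C5, in a ring that tolerates neither base nor oxidants. The key step exploits the array O=C1–C2=C3–C4(O)(C) with carbon substituents on C4 and C5. This is the oxidation pattern of a 2,5-disubstituted furan plus one exocyclic carbon: C1–C4 map onto the four furan carbons, the carbonyl oxygen onto the furan oxygen, and C5 onto a furfuryl carbinol carbon. In one sentence: a chiral-acid-catalysed oxa-Piancatelli rearrangement of the racemic 2,5-disubstituted furyl carbinol 9 creates the ring, the C4–C5 bond and the C4 stereocentre at once.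

## Logic of the disconnections

14 from 13: the O–CH3 bond of the chain ester is cut last. The free acid cannot pass through the organometallic steps, and the acetate must already be in place. Gain: none in skeleton, only compatibility. Demand: a hydrolysis at neutral pH that separates a primary-chain methyl ester from a tertiary allylic acetate.

13 from 12: the C5–H bond is re-formed (epimerisation at C5). C5 is the only enolisable carbon, so its configuration can be relayed from the fixed C4 under thermodynamic control. Gain: the key step only has to fix C4. Demand: acid rather than base, and a real energetic preference for trans carbon chains.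

12 from 11: the acetyl C–O bond at C4 is cut. Acetylating after ring formation keeps a leaving group off C4 while the ring is built. Demand: acylation of a hindered tertiary alcohol without base.

11 from 9 (through 10): the C4–C5 ring bond is cut, the C4–OH oxygen is returned to water, and the C1 carbonyl oxygen is reconnected to C4 as a furan oxygen. The ring and both stereocentres disappear, leaving a flat heteroarene with one stereocentre that does not matter. Regiochemistry is encoded in the precursor: the carbinol carbon must become C5 and the chain-bearing furan carbon must become C4. Demand: the forward 4π closure of 10 must occur with one sense of conrotation under a chiral counter-anion, without migration of the skipped alkene.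

9 from 5 and 7: the bond between the carbinol carbon and the furan is cut. This is convergent and puts the (Z)-alkene in from a commercial C6 unit with its geometry already set. Demand: a furyl nucleophile that tolerates a methyl ester, and an aldehyde that must not enolise.

7 from 6: oxidation-level change only. Demand: no migration of the β,γ-alkene.

5 from 4: the C–I bond at the free furan α-position is cut. Demand: mono-iodination of an electron-rich furan.

4 from 1 and 2 (through 3): the furan C2–CH2 bond is cut. Both partners are commercial and the ester is carried from the start. Demand: an sp3–sp2 coupling that tolerates the ester.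

## Other disconnections considered

Alternative 1: the first idea is to cut the C4–CH2 bond of the carboxyheptyl chain. The forward step is 1,2-addition of a C8 Grignard reagent A2 to the ketone of the monoketal A1, anti to the pentenyl group, followed by ketal hydrolysis, acetylation and oxidation of the chain end. The relative configuration would come out right. The absolute configuration, however, would rest on the α-stereocentre of A1, which is enolisable and gives no reliable source of a single enantiomer. A2 cannot carry the carboxyl oxidation level, so the chain end would have to be oxidised after the acetoxy enone exists. The plan needs more steps (ketal, silyl ether, two oxidations) and controls less than the chosen route.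

Alternative 2: cut C4–C5 as an aldol bond. The forward sequence is oxidative ring-opening of the 2,5-dialkylfuran A3 to the (Z)-enedione A4 and base-mediated intramolecular aldol addition. A4 has two enolisable methylene groups of equal acidity next to two equivalent enone carbonyls, so the regioisomer A5 should form alongside the wanted ring. The oxidant needed to open the furan (singlet oxygen, a peracid or N-bromosuccinimide) also attacks the skipped (Z)-alkene. The basic medium allows retro-aldol and elimination, and nothing controls absolute configuration. The chosen route encodes the regiochemistry in the carbinol carbon of 9 and uses no oxidant and no base.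

Alternative 3: cut the C4–O bond. The forward step is late γ-oxygenation of the 4,5-dialkylcyclopentenone A6 through its silyl dienol ether A7 (vinylogous Rubottom oxidation). A6 itself needs a multi-step enantioselective synthesis. A7 is a cyclopentadiene with a ring hydrogen and would scramble by 1,5-hydrogen shifts. The oxidant should approach anti to the pentenyl group, and α-attack competes with γ-attack. Peracids and dioxiranes also epoxidise the (Z)-alkene. This leaves more steps and several unsolved selectivities where the chosen route has one.

Key step: step 5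

Assumption 1: of the two C5 epimers of the 4-acetoxy-4,5-dialkylcyclopentenone, the one with trans carbon chains (the target) is taken to be the more stable, as in jasmonate-type rings where cis-dialkyl isomers relax to trans.

Assumption 2: the sense of induction of the chiral acid in step 5 cannot be predicted; the (R)-catalyst is written, and its (S)-antipode is used instead if it is the one that gives 4R.

## Steps

Step 1
Reactants: 1 methyl 8-bromooctanoate; 2 2-bromofuran
Product: 4 methyl 8-(furan-2-yl)octanoate, via alkylzinc bromide 3 (not isolated)
Conditions: Zn dust, I2 (5 mol %), DMA, 80 °C; then 2, PdCl2(dppf) (3 mol %), THF, 50 °C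
Reagents that add atoms: none
Why: Zinc insertion into the primary bromide gives an ester-tolerant alkylzinc bromide, and Negishi sp3–sp2 coupling at the furan α-bromide follows through zerovalent palladium (oxidative addition, transmetalation, reductive elimination), the bidentate dppf ligand suppressing β-hydride elimination.

Step 2
Reactants: 4 methyl 8-(furan-2-yl)octanoate
Product: 5 methyl 8-(5-iodofuran-2-yl)octanoate
Conditions: NIS (1.05 equiv), DMF, 0 °C, dark
Reagents that add atoms: N-iodosuccinimide, O=C1CCC(=O)N1I
Why: Electrophilic aromatic iodination should go to the free α-position of the 2-alkylfuran, its most nucleophilic site, and the by-product succinimide is too weak an acid to harm the furan.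

Step 3
Reactants: 6 (3Z)-hex-3-en-1-ol
Product: 7 (3Z)-hex-3-enal
Conditions: Dess–Martin periodinane (1.2 equiv), pyridine (3 equiv), CH2Cl2, 0 °C; pentane filtration, used at once as a solution
Reagents that add atoms: none
Why: Dess–Martin oxidation buffered with pyridine stops at the aldehyde and avoids the acid- or base-induced migration of the (Z)-alkene into conjugation; immediate use limits isomerisation.

Step 4
Reactants: 5 methyl 8-(5-iodofuran-2-yl)octanoate; 7 (3Z)-hex-3-enal
Product: 9 methyl 8-{5-[(3Z)-1-hydroxyhex-3-en-1-yl]furan-2-yl}octanoate (racemic), via furylmagnesium chloride 8 (not isolated)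
Conditions: i-PrMgCl·LiCl (1.05 equiv), THF, −40 °C; then 7 (1.3 equiv), −78 → −20 °C; aq. NH4Cl
Reagents that add atoms: none
Why: Iodine–magnesium exchange at a furan α-iodide is fast at −40 °C and spares the aliphatic methyl ester, and the furyl Grignard reagent then adds 1,2 to the aldehyde faster than to the ester; the carbinol centre is left racemic on purpose because step 5 erases it.

Step 5
Reactants: 9 methyl 8-{5-[(3Z)-1-hydroxyhex-3-en-1-yl]furan-2-yl}octanoate (racemic)
Product: 11 methyl 8-{(1R,5S)-1-hydroxy-4-oxo-5-[(2Z)-pent-2-en-1-yl]cyclopent-2-en-1-yl}octanoate, via dihydroxypentadienyl cation 10 (not isolated)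
Conditions: (R)-3,3'-bis(2,4,6-triisopropylphenyl)-1,1'-binaphthyl-2,2'-diyl N-triflylphosphoramide (10 mol %), H2O (10 equiv), toluene, 50 °C
Reagents that add atoms: water, O
Why: Proposed new method: the oxa-Piancatelli rearrangement is known in racemic form for 5-alkyl-2-furyl homoallyl carbinols in aqueous acid, and the proposal is to run it under a chiral N-triflylphosphoramide so that ring closure occurs in a chiral ion pair, the closest known reaction type being the chiral-phosphoric-acid-catalysed aza-Piancatelli rearrangement. The acid ionises the furfuryl alcohol, water adds to the chain-bearing furan carbon of the 2-alkylidenefuranium ion, and the resulting hemiketal opens to the 1,4-dihydroxypentadienyl cation 10. The cyclopentenone ring is closed between the two termini of 10 by a thermal conrotatory 4π electrocyclisation (C4–C5 bond, not a polar enolendo aldol), and proton loss gives the enone directly. C4 is set by the sense of conrotation, which the phosphoramide anion, hydrogen-bonded to both hydroxyl groups of 10, should bias toward one helical twist of the cation. C5 follows from C4 through conrotation of the out,out cation (oxygen and pentenyl both outward), which places hydroxyl and pentenyl trans, that is the 5S epimer that step 7 corrects. The step needs water to attack the substituted furan position, which the exocyclic oxocarbenium form directs, and needs the skipped (Z)-alkene to stay in place, which the mild temperature and the reversibility of carbinol ionisation favour. Racemic 9 suffices because its carbinol centre becomes planar in the cation.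

Step 6
Reactants: 11 methyl 8-{(1R,5S)-1-hydroxy-4-oxo-5-[(2Z)-pent-2-en-1-yl]cyclopent-2-en-1-yl}octanoate
Product: 12 methyl 8-{(1R,5S)-1-acetoxy-4-oxo-5-[(2Z)-pent-2-en-1-yl]cyclopent-2-en-1-yl}octanoate
Conditions: Ac2O (3 equiv), Sc(OTf)3 (2 mol %), MeCN, −20 °C
Reagents that add atoms: acetic anhydride, CC(=O)OC(C)=O
Why: Lewis-acid-catalysed acylation acetylates hindered tertiary alcohols at low temperature without base, so neither retro-aldol nor E1cB can start; ionisation of the C4–O bond is disfavoured because the cation would be a 4π antiaromatic hydroxycyclopentadienyl cation, and no stereocentre is touched.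

Step 7
Reactants: 12 methyl 8-{(1R,5S)-1-acetoxy-4-oxo-5-[(2Z)-pent-2-en-1-yl]cyclopent-2-en-1-yl}octanoate
Product: 13 methyl 8-{(1R,5R)-1-acetoxy-4-oxo-5-[(2Z)-pent-2-en-1-yl]cyclopent-2-en-1-yl}octanoate
Conditions: p-TsOH (5 mol %), CH2Cl2, 35 °C, to equilibrium; chromatography, recovered 12 resubmitted
Reagents that add atoms: none
Why: Acid-catalysed keto–enol equilibration at C5, the only enolisable position, relays the fixed C4 configuration to C5 and should favour the epimer with trans carbon chains (pentenyl cis to the smaller acetoxy group); acid is used because an enolate would expel acetate, and the acetate blocks retro-aldol.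

Step 8
Reactants: 13 methyl 8-{(1R,5R)-1-acetoxy-4-oxo-5-[(2Z)-pent-2-en-1-yl]cyclopent-2-en-1-yl}octanoate
Product: 14 8-{(1R,5R)-1-acetoxy-4-oxo-5-[(2Z)-pent-2-en-1-yl]cyclopent-2-en-1-yl}octanoic acid
Conditions: immobilised Candida antarctica lipase B, phosphate buffer pH 7.0/acetone, 30 °C
Reagents that add atoms: water, O
Why: Lipase-catalysed hydrolysis at neutral pH should cleave the unhindered methyl ester of the fatty-acid-like chain, while esters of tertiary alcohols are not accepted by this class of hydrolase; neutral conditions avoid E1cB loss of acetate, as in the enzymatic unmasking of base-labile prostaglandin esters.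

## Compound list

1 | methyl 8-bromooctanoate | COC(=O)CCCCCCCBr | starting material
2 | 2-bromofuran | Brc1ccco1 | starting material
3 | (8-methoxy-8-oxooctyl)zinc bromide | COC(=O)CCCCCCC[Zn]Br | intermediate
4 | methyl 8-(furan-2-yl)octanoate | COC(=O)CCCCCCCc1ccco1 | intermediate
5 | methyl 8-(5-iodofuran-2-yl)octanoate | COC(=O)CCCCCCCc1ccc(I)o1 | intermediate
6 | (3Z)-hex-3-en-1-ol | CC/C=C\CCO | starting material
7 | (3Z)-hex-3-enal | CC/C=C\CC=O | intermediate
8 | chloro[5-(8-methoxy-8-oxooctyl)furan-2-yl]magnesium (lithium chloride complex) | COC(=O)CCCCCCCc1ccc([Mg]Cl)o1 | intermediate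
9 | methyl 8-{5-[(3Z)-1-hydroxyhex-3-en-1-yl]furan-2-yl}octanoate (racemic) | CC/C=C\CC(O)c1ccc(CCCCCCCC(=O)OC)o1 | intermediate
10 | O-protonated methyl (10Z,12Z,15Z)-12-hydroxy-9-oxooctadeca-10,12,15-trienoate (1,4-dihydroxypentadienyl cation) | CC/C=C\C/C=C(O)/C=C\C(=[OH+])CCCCCCCC(=O)OC | intermediate
11 | methyl 8-{(1R,5S)-1-hydroxy-4-oxo-5-[(2Z)-pent-2-en-1-yl]cyclopent-2-en-1-yl}octanoate | CC/C=C\C[C@@H]1C(=O)C=C[C@@]1(CCCCCCCC(=O)OC)O | intermediate
12 | methyl 8-{(1R,5S)-1-acetoxy-4-oxo-5-[(2Z)-pent-2-en-1-yl]cyclopent-2-en-1-yl}octanoate | CC/C=C\C[C@@H]1C(=O)C=C[C@@]1(CCCCCCCC(=O)OC)OC(C)=O | intermediate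
13 | methyl 8-{(1R,5R)-1-acetoxy-4-oxo-5-[(2Z)-pent-2-en-1-yl]cyclopent-2-en-1-yl}octanoate | CC/C=C\C[C@H]1C(=O)C=C[C@@]1(CCCCCCCC(=O)OC)OC(C)=O | intermediate
14 | 8-{(1R,5R)-1-acetoxy-4-oxo-5-[(2Z)-pent-2-en-1-yl]cyclopent-2-en-1-yl}octanoic acid | CC/C=C\C[C@H]1C(=O)C=C[C@@]1(CCCCCCCC(=O)O)OC(C)=O | target

## Step count and least certain steps

Total step count: 8. Longest linear sequence: 7 steps (1 → 4 → 5 → 9 → 11 → 12 → 13 → 14); step 3 supplies 7 in one step.

Step 5 (key step, Proposed new method). Enantiocontrol may be lost because water competes for the hydrogen bonds of the ion pair or because an uncatalysed background rearrangement sets in at the temperature needed. The furfuryl cation may also lose a proton toward the side chain, moving the skipped alkene into conjugation. Fallback with known chemistry, setting out from 9 and returning at 11: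
- The rearrangement is run racemically with ZnCl2 in dioxane/water at reflux. This gives 11 together with its antipode, methyl 8-{(1S,5R)-1-hydroxy-4-oxo-5-[(2Z)-pent-2-en-1-yl]cyclopent-2-en-1-yl}octanoate F1.
- Luche reduction (NaBH4, CeCl3·7H2O, MeOH, −40 °C), with hydride anti to the pentenyl group, turns the pair into methyl 8-{(1R,4R,5R)-1,4-dihydroxy-5-[(2Z)-pent-2-en-1-yl]cyclopent-2-en-1-yl}octanoate F2 and its antipode, the (1S,4S,5S)-diol F3.
- Lipase-catalysed kinetic resolution of the secondary allylic alcohol with vinyl acetate is written for the case in which the enzyme acylates the unwanted antipode. It converts F3 into methyl 8-{(1S,4S,5S)-4-acetoxy-1-hydroxy-5-[(2Z)-pent-2-en-1-yl]cyclopent-2-en-1-yl}octanoate F4 and leaves F2.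
- MnO2 in CH2Cl2 oxidises F2 back to 11.

Step 7. The thermodynamic preference for the 5R epimer may be too small for a useful equilibrium, or the acid may induce loss or migration of the acetate. Fallback under kinetic control, setting out from 11 and returning at 13:
- TESOTf and Et3N in CH2Cl2 give methyl 8-{(1R)-2-[(2Z)-pent-2-en-1-yl]-1,3-bis(triethylsilyloxy)cyclopenta-2,4-dien-1-yl}octanoate F5.
- HF·pyridine in THF at −40 °C protonates the silyl enol ether at C5 from the face away from the bulky triethylsilyloxy group and then removes both silyl groups. This gives methyl 8-{(1R,5R)-1-hydroxy-4-oxo-5-[(2Z)-pent-2-en-1-yl]cyclopent-2-en-1-yl}octanoate F6.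
- Acetylation under the conditions of step 6 gives 13.

Step 4. The Grignard reagent may act as a base toward the doubly activated methylene group of 7 (enolisation and migration to the conjugated enal), or may attack the ester during the exchange. Fallback, setting out from 5 and 7 and returning at 9: Nozaki–Hiyama–Kishi coupling (CrCl2, 3 equiv; NiCl2, 2 mol %; DMF, room temperature). The furylchromium species is not basic and ignores esters. No new compound arises (F0).

Step 8. The enzyme may not accept the substrate, or slow loss of the tertiary acetate and elimination may accompany a long reaction. Fallback that keeps the acetate away from any hydrolysis, setting out from 11 and returning at 14: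
- Me3SnOH in 1,2-dichloroethane at 60 °C cleaves the methyl ester to 8-{(1R,5S)-1-hydroxy-4-oxo-5-[(2Z)-pent-2-en-1-yl]cyclopent-2-en-1-yl}octanoic acid F7.
- Ac2O/Sc(OTf)3 followed by aqueous work-up (which hydrolyses the mixed anhydride) gives 8-{(1R,5S)-1-acetoxy-4-oxo-5-[(2Z)-pent-2-en-1-yl]cyclopent-2-en-1-yl}octanoic acid F8.
- Acid equilibration as in step 7 gives 14.

Step 2. Over-iodination, oxidative ring-opening of the electron-rich furan, or decomposition of the iodofuran on handling may occur. Fallback that avoids halogenating the furan, setting out from 3 and returning at 9: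
- Coupling of 3 with an excess of commercial 2,5-dibromofuran (PdCl2(dppf), THF, 50 °C) gives methyl 8-(5-bromofuran-2-yl)octanoate F9.
- Bromine–magnesium exchange (i-PrMgCl·LiCl, THF, 0 °C) and addition to 7 at −78 °C give 9.

## Further compounds

F1 | step 5 | methyl 8-{(1S,5R)-1-hydroxy-4-oxo-5-[(2Z)-pent-2-en-1-yl]cyclopent-2-en-1-yl}octanoate (antipode of 11, formed with it as the racemate) | CC/C=C\C[C@H]1C(=O)C=C[C@]1(CCCCCCCC(=O)OC)O
F2 | step 5 | methyl 8-{(1R,4R,5R)-1,4-dihydroxy-5-[(2Z)-pent-2-en-1-yl]cyclopent-2-en-1-yl}octanoate | CC/C=C\C[C@@H]1[C@H](O)C=C[C@@]1(CCCCCCCC(=O)OC)O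
F3 | step 5 | methyl 8-{(1S,4S,5S)-1,4-dihydroxy-5-[(2Z)-pent-2-en-1-yl]cyclopent-2-en-1-yl}octanoate | CC/C=C\C[C@H]1[C@@H](O)C=C[C@]1(CCCCCCCC(=O)OC)O
F4 | step 5 | methyl 8-{(1S,4S,5S)-4-acetoxy-1-hydroxy-5-[(2Z)-pent-2-en-1-yl]cyclopent-2-en-1-yl}octanoate | CC/C=C\C[C@H]1[C@@H](OC(C)=O)C=C[C@]1(CCCCCCCC(=O)OC)O
F5 | step 7 | methyl 8-{(1R)-2-[(2Z)-pent-2-en-1-yl]-1,3-bis(triethylsilyloxy)cyclopenta-2,4-dien-1-yl}octanoate | CC/C=C\CC1=C(O[Si](CC)(CC)CC)C=C[C@@]1(CCCCCCCC(=O)OC)O[Si](CC)(CC)CC
F6 | step 7 | methyl 8-{(1R,5R)-1-hydroxy-4-oxo-5-[(2Z)-pent-2-en-1-yl]cyclopent-2-en-1-yl}octanoate | CC/C=C\C[C@H]1C(=O)C=C[C@@]1(CCCCCCCC(=O)OC)O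
F0 | step 4 | none | none
F7 | step 8 | 8-{(1R,5S)-1-hydroxy-4-oxo-5-[(2Z)-pent-2-en-1-yl]cyclopent-2-en-1-yl}octanoic acid | CC/C=C\C[C@@H]1C(=O)C=C[C@@]1(CCCCCCCC(=O)O)O
F8 | step 8 | 8-{(1R,5S)-1-acetoxy-4-oxo-5-[(2Z)-pent-2-en-1-yl]cyclopent-2-en-1-yl}octanoic acid | CC/C=C\C[C@@H]1C(=O)C=C[C@@]1(CCCCCCCC(=O)O)OC(C)=O
F9 | step 2 | methyl 8-(5-bromofuran-2-yl)octanoate | COC(=O)CCCCCCCc1ccc(Br)o1
A1 | alternative 1 | (5R)-4,4-dimethoxy-5-[(2Z)-pent-2-en-1-yl]cyclopent-2-en-1-one | CC/C=C\C[C@H]1C(OC)(OC)C=CC1=O
A2 | alternative 1 | bromo[8-(tert-butyldimethylsilyloxy)octyl]magnesium | Br[Mg]CCCCCCCCO[Si](C)(C)C(C)(C)C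
A3 | alternative 2 | methyl 8-{5-[(3Z)-hex-3-en-1-yl]furan-2-yl}octanoate | CC/C=C\CCc1ccc(CCCCCCCC(=O)OC)o1
A4 | alternative 2 | methyl (10Z,15Z)-9,12-dioxooctadeca-10,15-dienoate | CC/C=C\CCC(=O)/C=C\C(=O)CCCCCCCC(=O)OC
A5 | alternative 2 | methyl 7-{2-[(3Z)-hex-3-en-1-yl]-2-hydroxy-5-oxocyclopent-3-en-1-yl}heptanoate | CC/C=C\CCC1(O)C=CC(=O)C1CCCCCCC(=O)OC
A6 | alternative 3 | methyl 8-{(1S,5R)-4-oxo-5-[(2Z)-pent-2-en-1-yl]cyclopent-2-en-1-yl}octanoate | CC/C=C\C[C@H]1C(=O)C=C[C@@H]1CCCCCCCC(=O)OC
A7 | alternative 3 | methyl 8-{(5R)-5-[(2Z)-pent-2-en-1-yl]-4-(trimethylsilyloxy)cyclopenta-1,3-dien-1-yl}octanoate | CC/C=C\C[C@H]1C(O[Si](C)(C)C)=CC=C1CCCCCCCC(=O)OC
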